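## Retrosynthetic overview

1. Target ⇐ face-selective hydrogenation of the 4-methylidene lactone keto acid; the C4 methyl is set last, cis to CO2H.
2. 4-Methylidene acid ⇐ trans-2,3-disubstituted paraconic acid (side-chain ketone masked as a dioxolane) by C4 carboxylation and decarboxylative Mannich methylenation.
3. Paraconic acid ⇐ lactone N-acyl oxazolidinone ⇐ Evans syn-aldol (key C2–C3 bond) between a succinate imide and a C16 ketal aldehyde. The γ-lactone, the only ring of the target, closes right after the aldol by attack of the aldol hydroxyl on the succinate methyl ester.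
4. Aldehyde ⇐ ω-pentadecalactone (Weinreb opening, MeMgBr, ketalization, Swern); imide ⇐ (R)-4-benzyloxazolidinone + methyl succinyl chloride.

Assumption: (4R)-4-benzyl-1,3-oxazolidin-2-one is taken as a purchasable starting material (it is recovered after use); C2/C3/C4 in the text are oxolane locants of the target (C2 bears the chain, C3 the CO2H, C4 the methyl).

## Route

Step 1
Reactants: 1 ω-pentadecalactone (oxacyclohexadecan-2-one)
Product: 2 15-hydroxy-N-methoxy-N-methylpentadecanamide
Conditions: MeNHOMe·HCl (1.5 equiv), iPrMgCl (3 equiv), THF, −20 → 0 °C; aq. NH4Cl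
Reagents that add atoms: N,O-dimethylhydroxylamine hydrochloride, CNOC.Cl
Why: Weinreb aminolysis of the unstrained macrolactone by the in situ magnesium amide opens the ring to the hydroxy Weinreb amide, which cannot re-close to a 16-membered ring.

Step 2
Reactants: 2 15-hydroxy-N-methoxy-N-methylpentadecanamide
Product: 3 16-hydroxyhexadecan-2-one
Conditions: MeMgBr (3 equiv), THF, 0 °C → rt; aq. NH4Cl
Reagents that add atoms: methylmagnesium bromide, C[Mg]Br
Why: Weinreb ketone synthesis, in which the first equivalent only deprotonates the alcohol and the chelated tetrahedral adduct stops the Grignard addition at the methyl ketone.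

Step 3
Reactants: 3 16-hydroxyhexadecan-2-one
Product: 4 14-(2-methyl-1,3-dioxolan-2-yl)tetradecan-1-ol
Conditions: HOCH2CH2OH (5 equiv), p-TsOH·H2O (5 mol %), toluene, reflux, Dean–Stark
Reagents that add atoms: ethylene glycol (ethane-1,2-diol), OCCO
Why: Acid-catalysed ketalization driven by azeotropic water removal masks the methyl ketone so that it can be neither enolized in the aldol nor carboxylated later.

Step 4
Reactants: 4 14-(2-methyl-1,3-dioxolan-2-yl)tetradecan-1-ol
Product: 5 14-(2-methyl-1,3-dioxolan-2-yl)tetradecanal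
Conditions: (COCl)2, DMSO, CH2Cl2, −78 °C; Et3N, −78 → 0 °C
Reagents that add atoms: none
Why: Swern oxidation stops cleanly at the aldehyde under non-aqueous, base-buffered conditions that leave the dioxolane intact.

Step 5
Reactants: 6 (4R)-4-benzyl-1,3-oxazolidin-2-one; 7 methyl 4-chloro-4-oxobutanoate
Product: 9 methyl 4-[(4R)-4-benzyl-2-oxo-1,3-oxazolidin-3-yl]-4-oxobutanoate, via N-lithio oxazolidinone 8 (not isolated)
Conditions: n-BuLi, THF, −78 °C; then 7, −78 → 0 °C
Reagents that add atoms: none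
Why: N-acylation (nucleophilic acyl substitution) of the lithiated carbamate occurs at the acid chloride, which is far more electrophilic than the methyl ester.

Step 6
Reactants: 9 methyl 4-[(4R)-4-benzyl-2-oxo-1,3-oxazolidin-3-yl]-4-oxobutanoate; 5 14-(2-methyl-1,3-dioxolan-2-yl)tetradecanal
Product: 12 (4R)-4-benzyl-3-{(2S,3R)-2-[13-(2-methyl-1,3-dioxolan-2-yl)tridecyl]-5-oxooxolane-3-carbonyl}-1,3-oxazolidin-2-one, via Z-boron enolate 10 (not isolated), via syn-aldol adduct 11 (not isolated)
Conditions: Bu2BOTf (1.1 equiv), iPr2NEt (1.3 equiv), CH2Cl2, 0 °C; 5 (0.95 equiv), −78 → 0 °C; pH 7 buffer (KH2PO4/Na2HPO4), MeOH, 30% H2O2, 0 °C; then toluene, 60 °C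
Reagents that add atoms: none
Why: Evans syn-aldol, in which soft enolization of the imide (not the ester) gives the Z-boron enolate that adds to the aldehyde through a chair Zimmerman–Traxler transition state on the face away from the benzyl group, fixing C2 as S and C3 as R (syn in the open chain, hence trans in the ring), after which the new hydroxyl closes onto the methyl ester to form the γ-lactone.

Step 7
Reactants: 12 (4R)-4-benzyl-3-{(2S,3R)-2-[13-(2-methyl-1,3-dioxolan-2-yl)tridecyl]-5-oxooxolane-3-carbonyl}-1,3-oxazolidin-2-one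
Product: 14 (2S,3R)-2-[13-(2-methyl-1,3-dioxolan-2-yl)tridecyl]-5-oxooxolane-3-carboxylic acid, via peroxy acid 13 (not isolated)
Conditions: LiOH, 30% H2O2, THF/H2O (3:1), 0 °C; aq. Na2SO3; cold 1 M HCl to pH 3, fast extraction
Reagents that add atoms: hydrogen peroxide, OO
Why: Evans hydroperoxide cleavage of the imide attacks the exocyclic carbonyl selectively, sulfite reduces the peroxy acid, any lactone opened by hydroxide re-closes on acidification, and C3 is not enolized as its carboxylate.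

Step 8
Reactants: 14 (2S,3R)-2-[13-(2-methyl-1,3-dioxolan-2-yl)tridecyl]-5-oxooxolane-3-carboxylic acid
Product: 15 (2S,3R)-2-[13-(2-methyl-1,3-dioxolan-2-yl)tridecyl]-5-oxooxolane-3,4-dicarboxylic acid (C4 epimer mixture, crude, used at once)
Conditions: MeOMgOCO2Me (2 M in DMF, large excess), 135 °C, N2, 48 h; ice-cold 1 M HCl/CH2Cl2, fast extraction
Reagents that add atoms: methyl magnesium carbonate (methoxymagnesium methyl carbonate), COC(=O)O[Mg]OC
Why: Stiles carboxylation of the lactone α-CH2 is pulled forward by magnesium chelation of the resulting malonate, while the C3 carboxylate blocks deprotonation at C3 and the dioxolane keeps the methyl ketone from being carboxylated.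

Step 9
Reactants: 15 (2S,3R)-2-[13-(2-methyl-1,3-dioxolan-2-yl)tridecyl]-5-oxooxolane-3,4-dicarboxylic acid
Product: 18 (2S,3R)-4-methylidene-5-oxo-2-(14-oxopentadecyl)oxolane-3-carboxylic acid, via Mannich base 16 (not isolated), via ketal methylene acid 17 (not isolated)
Conditions: 37% aq. HCHO, PhNHMe, NaOAc, AcOH, rt, 2 h; extractive work-up; then 1 M HCl, THF, rt
Reagents that add atoms: formaldehyde, C=O; water, O
Why: Decarboxylative Mannich methylenation (Mannich reaction of the malonic half-acid with the iminium from HCHO and PhNHMe, then loss of CO2 and amine) installs the exocyclic alkene without touching C2 or C3, and the aqueous acid then hydrolyses the dioxolane to release the methyl ketone.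

Step 10
Reactants: 18 (2S,3R)-4-methylidene-5-oxo-2-(14-oxopentadecyl)oxolane-3-carboxylic acid
Product: 19 (2S,3R,4S)-4-methyl-5-oxo-2-(14-oxopentadecyl)oxolane-3-carboxylic acid (target)
Conditions: H2 (1 atm), Pd/C (10% Pd on carbon), EtOAc, rt, vigorous stirring; recrystallization
Reagents that add atoms: none
Why: Heterogeneous catalytic hydrogenation delivers H2 to the exocyclic alkene from the face opposite the adjacent C3 carboxyl group, so the methyl ends up cis to CO2H (4S), while ketone, lactone and acid are inert to Pd/C at 1 atm.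

## Compound list

1 | ω-pentadecalactone (oxacyclohexadecan-2-one) | O=C1CCCCCCCCCCCCCCO1 | starting material
2 | 15-hydroxy-N-methoxy-N-methylpentadecanamide | CON(C)C(=O)CCCCCCCCCCCCCCO | intermediate
3 | 16-hydroxyhexadecan-2-one | CC(=O)CCCCCCCCCCCCCCO | intermediate
4 | 14-(2-methyl-1,3-dioxolan-2-yl)tetradecan-1-ol | CC1(OCCO1)CCCCCCCCCCCCCCO | intermediate
5 | 14-(2-methyl-1,3-dioxolan-2-yl)tetradecanal | CC1(OCCO1)CCCCCCCCCCCCCC=O | intermediate
6 | (4R)-4-benzyl-1,3-oxazolidin-2-one | O=C1N[C@H](Cc2ccccc2)CO1 | starting material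
7 | methyl 4-chloro-4-oxobutanoate | COC(=O)CCC(Cl)=O | starting material
8 | lithium (4R)-4-benzyl-2-oxo-1,3-oxazolidin-3-ide (N-lithio derivative of 6) | [Li]N1[C@H](Cc2ccccc2)COC1=O | intermediate
9 | methyl 4-[(4R)-4-benzyl-2-oxo-1,3-oxazolidin-3-yl]-4-oxobutanoate | COC(=O)CCC(=O)N1[C@H](Cc2ccccc2)COC1=O | intermediate
10 | Z-dibutylboron enolate of 9 (O–B and CH2CO2Me cis on the enolate double bond) | CCCCB(CCCC)O/C(=C\CC(=O)OC)N1[C@H](Cc2ccccc2)COC1=O | intermediate
11 | methyl (3R,4S)-3-{[(4R)-4-benzyl-2-oxo-1,3-oxazolidin-3-yl]carbonyl}-4-hydroxy-17-(2-methyl-1,3-dioxolan-2-yl)heptadecanoate (syn-aldol) | CC1(OCCO1)CCCCCCCCCCCCC[C@H](O)[C@@H](CC(=O)OC)C(=O)N2[C@H](Cc3ccccc3)COC2=O | intermediate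
12 | (4R)-4-benzyl-3-{(2S,3R)-2-[13-(2-methyl-1,3-dioxolan-2-yl)tridecyl]-5-oxooxolane-3-carbonyl}-1,3-oxazolidin-2-one (trans lactone) | CC1(OCCO1)CCCCCCCCCCCCC[C@@H]2OC(=O)C[C@H]2C(=O)N3[C@H](Cc4ccccc4)COC3=O | intermediate
13 | (2S,3R)-2-[13-(2-methyl-1,3-dioxolan-2-yl)tridecyl]-5-oxooxolane-3-carboperoxoic acid | CC1(OCCO1)CCCCCCCCCCCCC[C@@H]2OC(=O)C[C@H]2C(=O)OO | intermediate
14 | (2S,3R)-2-[13-(2-methyl-1,3-dioxolan-2-yl)tridecyl]-5-oxooxolane-3-carboxylic acid | CC1(OCCO1)CCCCCCCCCCCCC[C@@H]2OC(=O)C[C@H]2C(=O)O | intermediate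
15 | (2S,3R)-2-[13-(2-methyl-1,3-dioxolan-2-yl)tridecyl]-5-oxooxolane-3,4-dicarboxylic acid (C4 epimer mixture) | CC1(OCCO1)CCCCCCCCCCCCC[C@@H]2OC(=O)C(C(=O)O)[C@H]2C(=O)O | intermediate
16 | (2S,3R)-4-{[methyl(phenyl)amino]methyl}-2-[13-(2-methyl-1,3-dioxolan-2-yl)tridecyl]-5-oxooxolane-3,4-dicarboxylic acid (C4 epimer mixture) | CC1(OCCO1)CCCCCCCCCCCCC[C@@H]2OC(=O)C(CN(C)c3ccccc3)(C(=O)O)[C@H]2C(=O)O | intermediate
17 | (2S,3R)-4-methylidene-2-[13-(2-methyl-1,3-dioxolan-2-yl)tridecyl]-5-oxooxolane-3-carboxylic acid | CC1(OCCO1)CCCCCCCCCCCCC[C@@H]2OC(=O)C(=C)[C@H]2C(=O)O | intermediate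
18 | (2S,3R)-4-methylidene-5-oxo-2-(14-oxopentadecyl)oxolane-3-carboxylic acid | CC(=O)CCCCCCCCCCCCC[C@@H]1OC(=O)C(=C)[C@H]1C(=O)O | intermediate
19 | (2S,3R,4S)-4-methyl-5-oxo-2-(14-oxopentadecyl)oxolane-3-carboxylic acid | CC(=O)CCCCCCCCCCCCC[C@@H]1OC(=O)[C@@H](C)[C@H]1C(=O)O | target

## Totals and risks

Total step count: 10. Longest linear sequence: 9 steps (steps 1–4, then 6–10); step 5 is a one-step side branch.

Three steps most likely to fail:

**Step 6 (aldol/lactonization).** Risks are incomplete ring closure onto the methyl ester, or attack of boron Lewis acid on the dioxolane. The fallback sets out from 6 (with 5) and comes back at 12. The acetic acid arm is masked as an allyl group. Compound 6 is acylated (n-BuLi, THF, −78 °C, pent-4-enoyl chloride) to (4R)-4-benzyl-3-(pent-4-enoyl)-1,3-oxazolidin-2-one F1. The same Bu2BOTf/iPr2NEt syn-aldol with 5 gives (4R)-4-benzyl-3-[(2R,3S)-3-hydroxy-16-(2-methyl-1,3-dioxolan-2-yl)-2-(prop-2-en-1-yl)hexadecanoyl]-1,3-oxazolidin-2-one F2. Ozonolysis of the terminal alkene (O3, CH2Cl2/MeOH, −78 °C; PPh3) lets the new aldehyde be trapped by the neighbouring hydroxyl as (4R)-4-benzyl-3-{(2S,3R)-5-hydroxy-2-[13-(2-methyl-1,3-dioxolan-2-yl)tridecyl]oxolane-3-carbonyl}-1,3-oxazolidin-2-one F3 (anomer mixture). Oxidation of the lactol (TEMPO cat., PhI(OAc)2, CH2Cl2) gives 12; the ring is thus closed by oxidation instead of acyl substitution.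

**Step 8 (Stiles carboxylation).** Risks are the 135 °C reaction, its reversibility, easy decarboxylation of crude 15, and the acidic work-up next to the ketal. The fallback sets out from 14 and comes back at 17. It replaces carboxylation by a direct enolate Mannich reaction. The dianion of 14 (LiN(SiMe3)2, 2.3 equiv, THF, −78 °C) is trapped with CH2=NMe2+ I− (N,N-dimethylmethyleneiminium iodide) to give (2S,3R,4S)-4-[(dimethylamino)methyl]-2-[13-(2-methyl-1,3-dioxolan-2-yl)tridecyl]-5-oxooxolane-3-carboxylic acid F4. Quaternization with MeI in MeOH gives {[(2S,3R,4S)-3-carboxy-2-[13-(2-methyl-1,3-dioxolan-2-yl)tridecyl]-5-oxooxolan-4-yl]methyl}trimethylammonium iodide F5. Elimination with aq. NaHCO3/CH2Cl2 gives 17, which is then only stirred with 1 M HCl/THF as in the second stage of step 9. This also bypasses the acidic HCHO/PhNHMe stage of step 9.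

**Step 10 (hydrogenation).** Risks are an insufficient cis:trans ratio, or Pd-promoted migration of the exocyclic alkene into the ring, which would destroy C3. The fallback sets out from 14 and comes back at 19. The stereocentre is set by protonation instead of hydrogenation. The dianion of 14 (NaN(SiMe3)2, 2.2 equiv, THF, −78 °C) is methylated with MeI anti to the carboxylate to give the all-trans acid (2S,3R,4R)-4-methyl-2-[13-(2-methyl-1,3-dioxolan-2-yl)tridecyl]-5-oxooxolane-3-carboxylic acid F6. The enolate is regenerated (LiN(iPr)2, 2.5 equiv, THF, −78 → −30 °C) and quenched at −78 °C with the bulky proton donor 2,6-di-tert-butyl-4-methylphenol. The proton arrives anti to the C3 carboxylate and gives (2S,3R,4S)-4-methyl-2-[13-(2-methyl-1,3-dioxolan-2-yl)tridecyl]-5-oxooxolane-3-carboxylic acid F7; the minor trans isomer is removed by crystallization. Ketal hydrolysis (1 M HCl, THF, rt) then gives 19. The selectivity of this protonation is less certain than the hydrogenation and would need to be checked.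

## Further compounds

F1 | step 6 | (4R)-4-benzyl-3-(pent-4-enoyl)-1,3-oxazolidin-2-one | C=CCCC(=O)N1[C@H](Cc2ccccc2)COC1=O
F2 | step 6 | (4R)-4-benzyl-3-[(2R,3S)-3-hydroxy-16-(2-methyl-1,3-dioxolan-2-yl)-2-(prop-2-en-1-yl)hexadecanoyl]-1,3-oxazolidin-2-one | CC1(OCCO1)CCCCCCCCCCCCC[C@H](O)[C@@H](CC=C)C(=O)N2[C@H](Cc3ccccc3)COC2=O
F3 | step 6 | (4R)-4-benzyl-3-{(2S,3R)-5-hydroxy-2-[13-(2-methyl-1,3-dioxolan-2-yl)tridecyl]oxolane-3-carbonyl}-1,3-oxazolidin-2-one (anomer mixture) | CC1(OCCO1)CCCCCCCCCCCCC[C@@H]2OC(O)C[C@H]2C(=O)N3[C@H](Cc4ccccc4)COC3=O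
F4 | step 8 | (2S,3R,4S)-4-[(dimethylamino)methyl]-2-[13-(2-methyl-1,3-dioxolan-2-yl)tridecyl]-5-oxooxolane-3-carboxylic acid | CC1(OCCO1)CCCCCCCCCCCCC[C@@H]2OC(=O)[C@H](CN(C)C)[C@H]2C(=O)O
F5 | step 8 | {[(2S,3R,4S)-3-carboxy-2-[13-(2-methyl-1,3-dioxolan-2-yl)tridecyl]-5-oxooxolan-4-yl]methyl}trimethylammonium iodide | CC1(OCCO1)CCCCCCCCCCCCC[C@@H]2OC(=O)[C@H](C[N+](C)(C)C)[C@H]2C(=O)O.[I-]
F6 | step 10 | (2S,3R,4R)-4-methyl-2-[13-(2-methyl-1,3-dioxolan-2-yl)tridecyl]-5-oxooxolane-3-carboxylic acid | CC1(OCCO1)CCCCCCCCCCCCC[C@@H]2OC(=O)[C@H](C)[C@H]2C(=O)O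
F7 | step 10 | (2S,3R,4S)-4-methyl-2-[13-(2-methyl-1,3-dioxolan-2-yl)tridecyl]-5-oxooxolane-3-carboxylic acid | CC1(OCCO1)CCCCCCCCCCCCC[C@@H]2OC(=O)[C@@H](C)[C@H]2C(=O)O
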